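## Retrosynthetic overview
1. Feature: on ring A the oxygens at C5, C7 and C8a, together with the C4 carbonyl on C4a, stand 1,3 to one another like the carbonyls of a tetraketide. The oxygens at C6, C8 and C3 sit on the carbons between them, so they can enter as α-methoxy groups of that chain.
2. Ring C (closed last): O1–C2 by cyclodehydration of a 1,3-diketone, whose C2–C3 bond comes from a Baker–Venkataraman shift of a 2,5-dimethoxybenzoate. Ring B is bought in.
3. Ring A (closed first): C4a–C8a by Claisen folding of methyl 2,4,8-trimethoxy-3,5,7-trioxooctanoate to a mirror-symmetric methoxyacetylphloroglucinol, followed by O-methylation at the future C7.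
4. Chain: the C4–C5 bond of the octanoate by γ-acylation of the dianion of methyl 2,4-dimethoxyacetoacetate (self-Claisen product of methyl methoxyacetate) with the dioxolane of methyl 4-methoxyacetoacetate, then unmasking.

Key step: step 5

Remark: the chain compounds and the 1,3-diketone hold only labile stereocentres α to carbonyl groups, so they are carried as mixtures of epimers and keto–enol tautomers and drawn in the keto form; the target has no stereocentre; pentamethoxybenzene, needed in one fallback only, is taken as a purchasable arene.

## Route

Step 1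
Reactants: 1 methyl methoxyacetate (two molecules)
Product: 2 methyl 2,4-dimethoxy-3-oxobutanoate (racemic)
Conditions: NaH (0.55 equiv per ester), THF, 0 °C → reflux; then 1 M HCl, 0 °C
Reagents that add atoms: none
Why: Claisen self-condensation in which the enolate of one ester acylates a second molecule and deprotonation of the β-keto ester formed pulls the equilibrium over, the C2 stereocentre arising racemic and labile, which is of no consequence.

Step 2
Reactants: 3 methyl 4-methoxyacetoacetate; 4 ethylene glycol
Product: 5 methyl 2-[2-(methoxymethyl)-1,3-dioxolan-2-yl]acetate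
Conditions: p-toluenesulfonic acid (cat.), toluene, Dean–Stark, reflux
Reagents that add atoms: none
Why: Acid-catalysed ketalisation with azeotropic removal of water masks the ketone only, so that the ester loses its acidic β-dicarbonyl methylene and can act as an acyl donor towards a strongly basic carbanion.

Step 3
Reactants: 2 methyl 2,4-dimethoxy-3-oxobutanoate; 5 methyl 2-[2-(methoxymethyl)-1,3-dioxolan-2-yl]acetate
Product: 7 methyl 2,4-dimethoxy-6-[2-(methoxymethyl)-1,3-dioxolan-2-yl]-3,5-dioxohexanoate (mixture of epimers), via dilithium dienediolate 6 (not isolated)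
Conditions: 2 (2.2 equiv), LiN(iPr)2 (4.5 equiv), THF, −78 → 0 °C; then 5 (1.0 equiv), −78 → 0 °C; AcOH, −78 °C
Reagents that add atoms: none
Why: Weiler-type γ-acylation of a β-keto ester dianion, in which the carbanion formed last (C4) is the more nucleophilic and attacks the ester of 5, the second equivalent of 6 takes up the acidic proton of the product, and the low temperature keeps proton transfer to 5 and E1cB opening of its dioxolane behind carbonyl addition, the new C4 stereocentre being unselective and labile.

Step 4
Reactants: 7 methyl 2,4-dimethoxy-6-[2-(methoxymethyl)-1,3-dioxolan-2-yl]-3,5-dioxohexanoate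
Product: 8 methyl 2,4,8-trimethoxy-3,5,7-trioxooctanoate (mixture of tautomers and epimers, taken on crude)
Conditions: 1 M HCl–THF (1:3), 0 °C → rt, stopped at full conversion
Reagents that add atoms: water, O
Why: Acid-catalysed ketal hydrolysis, eased by the enolisable C5 ketone through which the dioxolane can open as a β-alkoxy enone, is run dilute, cold and short because longer contact with acid would cyclodehydrate the freed 3,5,7-trione to a 4-pyranone, while the methyl ester and methyl ethers are inert.

Step 5
Reactants: 8 methyl 2,4,8-trimethoxy-3,5,7-trioxooctanoate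
Product: 10 2-methoxy-1-(2,4,6-trihydroxy-3,5-dimethoxyphenyl)ethan-1-one, via 2-(methoxyacetyl)-4,6-dimethoxycyclohexane-1,3,5-trione 9 (not isolated)
Conditions: Mg(OMe)2 (4 equiv), degassed MeOH, Ar, reflux; then 1 M HCl, 0 °C
Reagents that add atoms: none
Why: Mg(OMe)2 removes the most acidic protons, those of the C6 methylene between the C5 and C7 ketones, and binds 8 as a chelated polyenolate in which a second magnesium bridges the C3 ketone and the C1 ester and so polarises the ester carbonyl; C6 adds to C1, methoxide leaves and trione 9 enolises three times to the phenol, which makes the closure irreversible. The reaction type is the Claisen (Dieckmann-like) cyclisation of 3,5,7-triketo esters to acylphloroglucinols with Mg(OMe)2 or alkoxide, the laboratory counterpart of tetraketide folding, applied here to a chain that carries three methoxy groups. Ring A closes 6-exo-trig at the ester carbonyl, and only the C6–C1 bond (C4a–C8a of the flavone) is formed. No stereocentre is set, and the C2 and C4 epimers and all tautomers of 8 converge on one planar product. The step needs C-acylation at C6 to win over the C2-to-C7 aldol, over lactonisation of the C5 enolate oxygen onto C1 and over retro-Claisen cleavage: the aldol adduct would hold a quaternary C2 (OMe and CO2Me) and cannot dehydrate to a resorcylate, so it reverts, the 2-pyranone is reopened by methoxide in methanol, and the arene is the only sink. Retro-Claisen attack on the poorly enolised methoxy-bearing dicarbonyl units is the remaining threat and is the reason for weakly nucleophilic, chelating Mg(OMe)2 instead of NaOMe, and argon is needed because the polyphenolate is oxidised by air.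

Step 6
Reactants: 10 2-methoxy-1-(2,4,6-trihydroxy-3,5-dimethoxyphenyl)ethan-1-one
Product: 11 1-(2,6-dihydroxy-3,4,5-trimethoxyphenyl)-2-methoxyethan-1-one
Conditions: Me2SO4 (1.0 equiv), K2CO3 (1.0 equiv), acetone, Ar, rt → 40 °C
Reagents that add atoms: dimethyl sulfate, COS(=O)(=O)OC
Why: Williamson-type O-methylation under stoichiometric control, in which the hydroxyl para to the acyl group is the most acidic and is not tied to the ketone by a hydrogen bond, so one equivalent of base forms its phenoxide and one equivalent of the small, hard methylating agent caps it, ring C-methylation being shut out because every ring carbon is substituted.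

Step 7
Reactants: 11 1-(2,6-dihydroxy-3,4,5-trimethoxyphenyl)-2-methoxyethan-1-one; 12 2,5-dimethoxybenzoyl chloride
Product: 13 3-hydroxy-4,5,6-trimethoxy-2-(methoxyacetyl)phenyl 2,5-dimethoxybenzoate
Conditions: 12 (1.0 equiv, slow addition), Et3N (1.2 equiv), 4-(dimethylamino)pyridine (cat.), CH2Cl2, 0 °C → rt
Reagents that add atoms: none
Why: Nucleophile-catalysed O-acylation of a phenol by an acid chloride, in which the two ortho hydroxyls are equivalent by the mirror plane so only one mono-ester exists, and the hydroxyl left after the first acylation is locked in the chelate to the ketone and reacts more slowly.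

Step 8
Reactants: 13 3-hydroxy-4,5,6-trimethoxy-2-(methoxyacetyl)phenyl 2,5-dimethoxybenzoate
Product: 14 1-(2,6-dihydroxy-3,4,5-trimethoxyphenyl)-3-(2,5-dimethoxyphenyl)-2-methoxypropane-1,3-dione (racemic, labile)
Conditions: KOtBu (3.2 equiv), THF, 0 °C → rt; then 1 M HCl
Reagents that add atoms: none
Why: Baker–Venkataraman rearrangement, in which the enolate of the methoxyacetyl group attacks the neighbouring aryl ester through a six-membered transition state and releases the phenoxide, three equivalents of base covering the free phenol, the enolate and the acidic diketone, and the new stereocentre disappearing in the next step.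

Step 9
Reactants: 14 1-(2,6-dihydroxy-3,4,5-trimethoxyphenyl)-3-(2,5-dimethoxyphenyl)-2-methoxypropane-1,3-dione
Product: 15 grantioidinin, 2-(2,5-dimethoxyphenyl)-5-hydroxy-3,6,7,8-tetramethoxy-4H-chromen-4-one
Conditions: H2SO4 (cat.), AcOH, 90 °C
Reagents that add atoms: none
Why: Acid-catalysed cyclodehydration of an o-hydroxyaryl 1,3-diketone (6-exo-trig hemiketal formation at the aroyl carbonyl, then loss of water) closes ring C, either of the two equivalent phenols giving the same chromenone while the other stays as the chelated 5-OH, and the aryl methyl ethers survive catalytic acid.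

## Compound list
1 | methyl methoxyacetate | COCC(=O)OC | starting material
2 | methyl 2,4-dimethoxy-3-oxobutanoate (racemic) | COCC(=O)C(OC)C(=O)OC | intermediate
3 | methyl 4-methoxyacetoacetate | COCC(=O)CC(=O)OC | starting material
4 | ethylene glycol | OCCO | starting material
5 | methyl 2-[2-(methoxymethyl)-1,3-dioxolan-2-yl]acetate | COCC1(CC(=O)OC)OCCO1 | intermediate
6 | dilithium 1,2,4-trimethoxybuta-1,3-diene-1,3-diolate (dianion of 2, not isolated) | [Li+].[Li+].COC=C([O-])C(OC)=C([O-])OC | intermediate
7 | methyl 2,4-dimethoxy-6-[2-(methoxymethyl)-1,3-dioxolan-2-yl]-3,5-dioxohexanoate (mixture of epimers) | COCC1(CC(=O)C(OC)C(=O)C(OC)C(=O)OC)OCCO1 | intermediate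
8 | methyl 2,4,8-trimethoxy-3,5,7-trioxooctanoate (mixture of tautomers and epimers) | COCC(=O)CC(=O)C(OC)C(=O)C(OC)C(=O)OC | intermediate
9 | 2-(methoxyacetyl)-4,6-dimethoxycyclohexane-1,3,5-trione (not isolated) | COCC(=O)C1C(=O)C(OC)C(=O)C(OC)C1=O | intermediate
10 | 2-methoxy-1-(2,4,6-trihydroxy-3,5-dimethoxyphenyl)ethan-1-one | COCC(=O)c1c(O)c(OC)c(O)c(OC)c1O | intermediate
11 | 1-(2,6-dihydroxy-3,4,5-trimethoxyphenyl)-2-methoxyethan-1-one | COCC(=O)c1c(O)c(OC)c(OC)c(OC)c1O | intermediate
12 | 2,5-dimethoxybenzoyl chloride | COc1ccc(OC)c(C(=O)Cl)c1 | starting material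
13 | 3-hydroxy-4,5,6-trimethoxy-2-(methoxyacetyl)phenyl 2,5-dimethoxybenzoate | COCC(=O)c1c(O)c(OC)c(OC)c(OC)c1OC(=O)c1cc(OC)ccc1OC | intermediate
14 | 1-(2,6-dihydroxy-3,4,5-trimethoxyphenyl)-3-(2,5-dimethoxyphenyl)-2-methoxypropane-1,3-dione (racemic) | COc1ccc(OC)c(C(=O)C(OC)C(=O)c2c(O)c(OC)c(OC)c(OC)c2O)c1 | intermediate
15 | grantioidinin, 2-(2,5-dimethoxyphenyl)-5-hydroxy-3,6,7,8-tetramethoxy-4H-chromen-4-one | COc1ccc(OC)c(-c2oc3c(OC)c(OC)c(OC)c(O)c3c(=O)c2OC)c1 | target

## Step count and risks
Total step count: 9. Longest linear sequence: 8 (steps 1, 3, 4, 5, 6, 7, 8, 9). Step 2 is a one-step branch.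

**Step 5 (key step).**
- What may go wrong: methoxide may fragment the methoxy-bearing β-dicarbonyl units by retro-Claisen cleavage. The chain may also drain into O-acylation before the C–C closure takes place.
- Fallback (ring A taken from an arene, no folding): it sets out from 1 and comes back at 11, so steps 2 to 6 drop out.
- Ester 1 is converted with MeNH(OMe)·HCl and iPrMgCl in THF into N,2-dimethoxy-N-methylacetamide F1.
- Pentamethoxybenzene F2 is deprotonated with n-BuLi in THF at 0 °C at its only C–H, which lies between two methoxy groups (directed ortho-metalation). This gives pentamethoxyphenyllithium F3.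
- Addition of F3 to F1 (Weinreb ketone synthesis) should give 2-methoxy-1-(2,3,4,5,6-pentamethoxyphenyl)ethan-1-one F4.
- Excess BCl3 in CH2Cl2 (−78 °C → rt) then cleaves the two aryl methyl ethers ortho to the ketone through boron chelates and should deliver 11.

**Step 4.**
- What may go wrong: the dioxolane, deactivated by its two electron-poor neighbours, may hydrolyse slowly. The trione already freed would meanwhile cyclodehydrate under acid.
- Fallback (no mask, chain grown from the other end): it sets out from 2 and comes back at 8, so steps 2 to 4 drop out.
- Dienediolate 6, made from 2 as in step 3, is acetylated at C4 with N-methoxy-N-methylacetamide to give methyl 2,4-dimethoxy-3,5-dioxohexanoate F5.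
- LiN(iPr)2 (3.3 equiv, THF, −78 → 0 °C) converts F5 into trilithium 1,2,4-trimethoxyhexa-1,3,5-triene-1,3,5-triolate F6, whose last-formed carbanion sits on the terminal methyl carbon.
- That carbon is acylated by 1 (terminal acylation of a diketo ester trianion). A quench with AcOH should give 8 without any acid treatment of the chain.

**Step 6.**
- What may go wrong: methylation may spill over to an ortho hydroxyl or run on to a dimethyl ether, because the para hydroxyl is flanked by two methoxy groups.
- Fallback (methylation postponed to the flavone, where chelation switches the rival hydroxyl off): it sets out from 10 and 12 and comes back at 15, so steps 6 to 9 drop out.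
- Chloride 12 with 2,5-dimethoxybenzoic acid and Et3N in CH2Cl2 gives 2,5-dimethoxybenzoic anhydride F7.
- Ketone 10 is heated with F7 and potassium 2,5-dimethoxybenzoate at 170–180 °C (Allan–Robinson flavone synthesis).
- The crude melt is boiled with aqueous ethanolic KOH to remove phenolic esters. This should give 2-(2,5-dimethoxyphenyl)-5,7-dihydroxy-3,6,8-trimethoxy-4H-chromen-4-one F8.
- Me2SO4 (1 equiv) and K2CO3 in acetone then methylate only the 7-OH, since the 5-OH is held by the C4 carbonyl, and give 15.

## Further compounds
F1 | step 5 | N,2-dimethoxy-N-methylacetamide | COCC(=O)N(C)OC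
F2 | step 5 | pentamethoxybenzene (bought in) | COc1cc(OC)c(OC)c(OC)c1OC
F3 | step 5 | pentamethoxyphenyllithium | [Li]c1c(OC)c(OC)c(OC)c(OC)c1OC
F4 | step 5 | 2-methoxy-1-(2,3,4,5,6-pentamethoxyphenyl)ethan-1-one | COCC(=O)c1c(OC)c(OC)c(OC)c(OC)c1OC
F5 | step 4 | methyl 2,4-dimethoxy-3,5-dioxohexanoate | CC(=O)C(OC)C(=O)C(OC)C(=O)OC
F6 | step 4 | trilithium 1,2,4-trimethoxyhexa-1,3,5-triene-1,3,5-triolate | [Li+].[Li+].[Li+].C=C([O-])C(OC)=C([O-])C(OC)=C([O-])OC
F7 | step 6 | 2,5-dimethoxybenzoic anhydride | COc1ccc(OC)c(C(=O)OC(=O)c2cc(OC)ccc2OC)c1
F8 | step 6 | 2-(2,5-dimethoxyphenyl)-5,7-dihydroxy-3,6,8-trimethoxy-4H-chromen-4-one | COc1ccc(OC)c(-c2oc3c(OC)c(O)c(OC)c(O)c3c(=O)c2OC)c1
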